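The 1H-isochromene (ring A = dimethoxybenzene, ring B = pyran) is cut at the two bonds that flank its O–CH2 unit: C1–C8a, from the benzylic CH2 to ring A, and O2–C3, from the ring oxygen to the aroyl-bearing enol-ether carbon. This leaves a CH2–O fragment, supplied as (tributylstannyl)methanol, and an ortho-bromoaryl ynone whose alkyne carbons become C3 and C4. In one flask, Stille hydroxymethylation at C8a is followed by phosphine-catalysed anti-Michael (α-umpolung) addition of the new hydroxyl to C3. This formal [4+2] annulation exploits the 1,4-relationship of C8a and C3 across the aryl alkyne and closes ring B of the finished target.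

Key step: step 3

Remark: the target has no stereocentre and its only non-aromatic C=C bond lies in ring B, so no descriptor is needed; (tributylstannyl)methanol 5 is taken as a purchasable reagent.

Step 1
Reactants: 1 2-bromo-4,5-dimethoxybenzaldehyde
Product: 2 1-bromo-2-ethynyl-4,5-dimethoxybenzene
Conditions: dimethyl (1-diazo-2-oxopropyl)phosphonate (1.3 equiv), K2CO3 (2 equiv), MeOH, 0 → 25 °C
Reagents that add atoms: dimethyl (1-diazo-2-oxopropyl)phosphonate, CC(=O)C(=[N+]=[N-])P(=O)(OC)OC
Why: Seyferth–Gilbert homologation in its Ohira–Bestmann form: methanolysis of the acetyl group frees the diazomethylphosphonate anion, which olefinates the aldehyde, and loss of N2 with 1,2-hydride shift of the alkylidene carbene should give the terminal alkyne while the aryl bromide and the methyl ethers are inert to K2CO3/MeOH.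

Step 2
Reactants: 2 1-bromo-2-ethynyl-4,5-dimethoxybenzene; 3 2,4-dimethoxybenzoyl chloride
Product: 4 3-(2-bromo-4,5-dimethoxyphenyl)-1-(2,4-dimethoxyphenyl)prop-2-yn-1-one
Conditions: PdCl2(PPh3)2 (2 mol%), CuI (4 mol%), Et3N (1.5 equiv), THF, 25 °C
Reagents that add atoms: none
Why: Acyl Sonogashira coupling: the acid chloride adds oxidatively to zerovalent palladium at 25 °C far faster than the electron-rich, ortho-substituted aryl bromide, and the copper acetylide of 2 transmetalates so that reductive elimination should give the ynone.

Step 3
Reactants: 4 3-(2-bromo-4,5-dimethoxyphenyl)-1-(2,4-dimethoxyphenyl)prop-2-yn-1-one; 5 (tributylstannyl)methanol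
Product: 7 (2,4-dimethoxyphenyl)(6,7-dimethoxy-1H-isochromen-3-yl)methanone, via hydroxymethyl ynone 6 (not isolated)
Conditions: 5 (1.3 equiv), Pd(PPh3)4 (5 mol%), 1,4-dioxane, 95 °C; then PBu3 (20 mol%), 50 °C, same flask
Reagents that add atoms: none
Why: Proposed new method: zerovalent palladium inserts into the only C–Br bond of 4, the hydroxymethyl group of 5 is transferred from tin and reductive elimination forms the C1–C8a bond of 6, as in the known Stille hydroxymethylation of aryl halides that is followed in the flask by lactonisation to phthalides. PBu3 then adds to the arene-bound alkyne carbon C4 (the β-carbon of the ynone), the vinyl anion takes the proton of the benzylic OH, and the tethered alkoxide attacks the ketone-bearing carbon C3 of the vinylphosphonium ion to form the O2–C3 bond; proton transfer from C3 to C4 and loss of PBu3 leave the C3=C4 double bond, the closest known type being the phosphine-catalysed α-umpolung addition of N–H and O–H pronucleophiles to ynoates and ynones. Ring B closes 6-endo-trig on the vinylphosphonium ion, which is 6-endo-dig with respect to the alkyne of 6. No stereocentre is formed and the ring fixes the geometry of the C3=C4 bond. The step needs attack at C3 instead of 5-exo oxa-Michael addition at C4; the phosphonium group on C4 blocks that carbon and makes C3 the electrophilic terminus, and the neutral Stille stage produces no alkoxide that could add in the base-mediated sense before the phosphine acts.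

Compound list
1 | 2-bromo-4,5-dimethoxybenzaldehyde | COc1cc(Br)c(C=O)cc1OC | starting material
2 | 1-bromo-2-ethynyl-4,5-dimethoxybenzene | COc1cc(Br)c(C#C)cc1OC | intermediate
3 | 2,4-dimethoxybenzoyl chloride | COc1ccc(C(=O)Cl)c(OC)c1 | starting material
4 | 3-(2-bromo-4,5-dimethoxyphenyl)-1-(2,4-dimethoxyphenyl)prop-2-yn-1-one | COc1ccc(C(=O)C#Cc2cc(OC)c(OC)cc2Br)c(OC)c1 | intermediate
5 | (tributylstannyl)methanol | CCCC[Sn](CCCC)(CCCC)CO | starting material
6 | 1-(2,4-dimethoxyphenyl)-3-[2-(hydroxymethyl)-4,5-dimethoxyphenyl]prop-2-yn-1-one | COc1ccc(C(=O)C#Cc2cc(OC)c(OC)cc2CO)c(OC)c1 | intermediate (not isolated)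
7 | (2,4-dimethoxyphenyl)(6,7-dimethoxy-1H-isochromen-3-yl)methanone | COc1ccc(C(=O)C2=Cc3cc(OC)c(OC)cc3CO2)c(OC)c1 | target

Total step count: 3
Longest linear sequence: 3 steps (1 → 2 → 4 → 7)

Steps most likely to fail

1. Step 3 (Proposed new method). Transfer of the sp3 hydroxymethyl group from tin may be slow, so that protodebromination or carbopalladation of a second ynone molecule competes. Alcohol 6 may also close in the 5-exo oxa-Michael sense at C4 under palladium or tin Lewis acids before the phosphine acts, or the phosphine may start oligomerisation of the ynone. The fallback uses known chemistry only, sets out from aldehyde 1 and returns to the route at target 7 through ether formation and aldol ring closure. Aldehyde 1 is protected with ethylene glycol (TsOH, toluene, Dean–Stark) as 2-(2-bromo-4,5-dimethoxyphenyl)-1,3-dioxolane F1. Bromine–lithium exchange (n-BuLi, THF, −78 °C) and quench with paraformaldehyde should give [2-(1,3-dioxolan-2-yl)-4,5-dimethoxyphenyl]methanol F2. Acid chloride 3 and diazomethane (Et2O, 0 °C) should give 2-diazo-1-(2,4-dimethoxyphenyl)ethan-1-one F3. Its Rh2(OAc)4-catalysed O–H insertion into F2 (CH2Cl2, 25 °C) should give the keto ether 2-{[2-(1,3-dioxolan-2-yl)-4,5-dimethoxyphenyl]methoxy}-1-(2,4-dimethoxyphenyl)ethan-1-one F4. Aqueous HCl in THF should free the aldehyde 2-{[2-(2,4-dimethoxyphenyl)-2-oxoethoxy]methyl}-4,5-dimethoxybenzaldehyde F5. Piperidine/AcOH in toluene at 80 °C should then close ring B by intramolecular aldol condensation to 7; the O–CH2–C(=O) methylene is the only enolisable position.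

2. Step 2. Oxidative addition at the aryl bromide may compete and lead to aryl–alkyne oligomers. Oxidative homocoupling of the copper acetylide and conjugate addition of chloride or amine to the ynone are further losses. The fallback sets out from alkyne 2 and returns at ynone 4 without palladium. Deprotonation of 2 with EtMgBr (THF, 40 °C; the aryl bromide does not exchange) and addition to 2,4-dimethoxybenzaldehyde should give racemic 3-(2-bromo-4,5-dimethoxyphenyl)-1-(2,4-dimethoxyphenyl)prop-2-yn-1-ol F6. Oxidation with MnO2 (CH2Cl2, 25 °C) should give 4.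

3. Step 1. Addition of the diazophosphonate anion to the electron-rich, ortho-hindered aldehyde may be sluggish, so that the reagent decomposes first. The fallback sets out from aldehyde 1 and returns at alkyne 2 by olefination and elimination. Wittig reaction with the ylide from (chloromethyl)triphenylphosphonium chloride and NaHMDS (THF, −78 → 0 °C) should give 1-bromo-2-(2-chloroethenyl)-4,5-dimethoxybenzene F7 as an E/Z mixture. LDA (2.5 equiv, THF, −78 °C) should eliminate HCl from both isomers and give 2 after NH4Cl quench.

Further compounds
F1 | step 3 | 2-(2-bromo-4,5-dimethoxyphenyl)-1,3-dioxolane | COc1cc(Br)c(C2OCCO2)cc1OC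
F2 | step 3 | [2-(1,3-dioxolan-2-yl)-4,5-dimethoxyphenyl]methanol | COc1cc(CO)c(C2OCCO2)cc1OC
F3 | step 3 | 2-diazo-1-(2,4-dimethoxyphenyl)ethan-1-one | COc1ccc(C(=O)C=[N+]=[N-])c(OC)c1
F4 | step 3 | 2-{[2-(1,3-dioxolan-2-yl)-4,5-dimethoxyphenyl]methoxy}-1-(2,4-dimethoxyphenyl)ethan-1-one | COc1ccc(C(=O)COCc2cc(OC)c(OC)cc2C2OCCO2)c(OC)c1
F5 | step 3 | 2-{[2-(2,4-dimethoxyphenyl)-2-oxoethoxy]methyl}-4,5-dimethoxybenzaldehyde | COc1ccc(C(=O)COCc2cc(OC)c(OC)cc2C=O)c(OC)c1
F6 | step 2 | 3-(2-bromo-4,5-dimethoxyphenyl)-1-(2,4-dimethoxyphenyl)prop-2-yn-1-ol (racemate) | COc1ccc(C(O)C#Cc2cc(OC)c(OC)cc2Br)c(OC)c1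
F7 | step 1 | 1-bromo-2-(2-chloroethenyl)-4,5-dimethoxybenzene (E/Z mixture) | COc1cc(Br)c(C=CCl)cc1OC
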